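## Structural features

Pervilleanone is an isoflavanone: benzo ring A is fused to the dihydropyranone ring C (O1, C2H2, C3H, C4=O, C4a, C8a), and ring B is bonded to C3 through C1'. Ring A carries only the C7 hydroxyl and nothing at C5. Ring B is substituted everywhere except C6': hydroxyl at C2', methoxy at C3' and C4', and a 2-methylbut-3-en-2-yl (reverse prenyl) group at C5' whose quaternary carbon sits next to the C4' methoxy group. The only stereocentre is C3 (R); it has no stereogenic neighbour and, being tertiary, benzylic and alpha to the C4 ketone, it is lost by enolisation in base and more slowly in acid. Other fragile points are the C2' hydroxyl (it can add to the C4 carbonyl and dehydrate to a benzofuran in acid), the monosubstituted alkene (no heterogeneous hydrogenation) and the two free phenols (they must be masked against arynes and oxidants). The real difficulty is therefore the late, mild creation of C3 in one configuration, together with regiocontrol in a ring A that has a single oxygen and in a ring B with four contiguous substituents. The key step uses the fact that O1 and the C4 carbonyl sit on the adjacent ring A carbons C8a and C4a. That is the ortho-acylphenol pattern left when an aryne inserts into the acyl C–O bond of a carboxylic acid, and if the acid already holds C2, C3 and ring B with a leaving group on C2, the phenolate closes ring C at once.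

## Logic of the disconnections

30 to 29: the two phenolic O–CH2 acetal bonds are cut. The phenols must stay masked through aryne, hydride-transfer and oxidation chemistry. Nothing is simplified in the skeleton, and the forward cleavage must neither enolise C3 nor dehydrate the 2'-hydroxy ketone.

29 to 28 to 26: the C3–H and C2–H bonds are cut (with a passing C4–H bond in 28), which takes the stereocentre back to the flat chromone 26. A centre alpha to a ketone cannot be carried through the earlier steps, so it is made late. Because it is formed by protonation, the forward reduction is run through the C4 alcohol 28, where dynamic kinetic resolution ties C3 to the catalyst-controlled C4, and the reoxidation must leave C3 alone.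

26 to 25: the C5–H bond is replaced by C5–Cl. The chlorine is put back as the element that polarises the aryne, which turns an unselective 4-oxygenated aryne into a selective one. The price is a later hydrodechlorination that must spare the vinyl group and the enone.

25 to 21 and 7: O1–C8a, C4–C4a and O1–C2 are cut, the three bonds that an aryne and a beta-methoxyacrylic acid form in one flask. The molecule falls into two arenes of similar size and ring C disappears. The forward step needs attack at C8a only, acyl transfer faster than protonation, and a leaving group on C2.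

7 to 6 to 2 to 1: the acetal O–CH2, the O–S bond of the triflate and the C–Si bond are cut, and the C–Si bond is traced to a C–Br bond through silyl migration from the neighbouring oxygen. That migration makes the two hydroxyls of a resorcinol differ without a selective protection. 1 is symmetrical and commercial. The bromination must go to the carbon between hydroxyl and chlorine, and the aryllithium must rearrange before it can lose chloride.

21 to 20 to 19 to 16 and 17: after the ester and enol-ether O–C bonds, C1'–C3 and C2–C3 are cut. The formyl carbon of 16 becomes C2, the diazo carbon of 17 becomes C3 and receives ring B by a 1,2-shift. No aryl halide or separate arylacetic acid is needed. The forward step needs aryl rather than hydride migration under a Lewis acid that spares the acetal.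

16 to 15 to 13: the O4'–CH3 bond, then the C5'–C bond to the quaternary carbon, are cut, the latter reconnected as an O4'–CH2 allyl ether. A [3,3] shift puts the reverse prenyl group ortho to oxygen and forms the crowded quaternary carbon intramolecularly. It requires the para position to be blocked (the formyl group does this) and only one ortho carbon to be free.

13 to 12 to 10 and 11 to 8: the O2' acetal bond, the O4'–CH2 bond and C1'–CHO are cut. The formyl group breaks the symmetry of 8 and, through its hydrogen bond, distinguishes O2' from O4'. 8 is symmetrical and commercial. The forward steps need monoformylation and alkylation at O4' only.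

## Other disconnections considered

Alternative 1: The cut is at C5'–C (quaternary carbon) and C4'–O of ring B together. In the forward step a hindered lithium amide would deprotonate the silyl ether A2 between bromine and methoxy, and loss of bromide would give an aryne across C4'–C5'. An allylic 3-methylbut-2-enyl Grignard reagent would add at C5' through its dimethyl-substituted end, and the arylmagnesium left at C4' would be oxidised through a borate and peroxide to give A1.
- In its favour: two neighbouring substituents of the crowded ring arrive in one flask, the C3' methoxy steers the addition by the same inductive polarisation that chlorine supplies in the chosen plan, and the quaternary carbon is made cold. For this part it is the better plan on step count: A1 would need two steps, while the chosen route needs five to reach 15, one of them at 190 °C.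
- Against it here: it solves ring B only. C1' of A1 is unsubstituted, so methylation, exchange of the silyl ether and introduction of a carbon ortho to O2' must follow; counted to the level of 16 the two routes are about equal in length. Ring C and C3 still need a separate idea.
- Mechanism: the Grignard reagent may react through either allylic end, the amide base competes as a nucleophile, and the arylmagnesium to be oxidised is flanked on both sides. The sigmatropic route of the chosen plan has fewer such open points. The idea could replace steps 5 to 8 without touching the key step.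

Alternative 2: The cut is at C3–C4. In the forward step base would expel sulfinate from the 2-(1-sulfonylalkyl)phenol A4 to give a ring B ortho-quinone methide whose exocyclic carbon is C3. The ring A aldehyde, tethered through O1–C2, would form a Breslow intermediate with a chiral triazolylidene and add to C3 (an intramolecular Stetter-type addition), closing ring C and giving A3.
- In its favour: ring C, the ketone and the stereocentre come from one catalytic asymmetric C–C bond formation at the final oxidation level, the C2' hydroxyl is released by the reaction itself, and no chlorine is needed. After the ring closure it is the better plan: one desilylation, against the reduction–oxidation detour of steps 14 and 15 and an acetal cleavage once C3 exists.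
- Against it here: the step needs base, and its product carries the C3–H that base removes, so the enantiomeric purity could be eroded in the same flask. The quinone methide has hydrogens on C2 and could tautomerise to a vinyl phenol or lose the ring A phenolate. Attack at a substituted quinone methide terminus of this ring B is crowded.
- Comparison: both plans need a ring B aldehyde of the type of 16 (equal), and assembling A4 from it would take about as many steps as 16 to 21. The alternative controls C3 directly; the chosen plan does so indirectly, by hydride transfer with dynamic kinetic resolution, a reaction type with a broad record on 3-arylchromanones.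

Alternative 3: The cut is at C2–C3. In the forward step the diazo deoxybenzoin A6 would lose N2 on a chiral dirhodium tetracarboxylate and the carbene at C3 would insert into a C–H bond of the ring A methoxy group ortho to the ketone; the methoxy carbon would become C2 and A5 would result.
- In its favour: A6 is convergent (acylation, diazo transfer), and the conditions are neutral, so the new stereocentre is not endangered while it forms. On this point it is better than alternative 2 and at least the equal of the chosen plan. The silyl ethers would come off with buffered fluoride, milder than step 16, and there is no redox detour and no chlorine.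
- Against it here: the insertion is a 1,6-insertion into a primary C–H bond, whereas the established enantioselective cases close five-membered rings at secondary or benzylic positions. Attack of the carbene on the lone pair of the same methoxy oxygen would give a five-membered oxonium ylide and then a 2-methylbenzofuranone. The C2' silyloxy group and the vinyl group of a second molecule are further traps, and diazo transfer between two ortho-substituted arenes is hindered.
- Comparison: the alternative uses a methyl ether as C2, which is more economical than bringing C2 in with 17. Its site selectivity is open, while the polar steps of the chosen plan are predictable. If the insertion worked it would probably be two or three steps shorter from the ring B aldehyde.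

Key step: step 12

Remark: 19 is drawn as the hydrogen-bonded Z enol and 20 to 22 and 24 as E enol ethers; the geometry is lost in the enolate of step 12 and does not affect the outcome.
Remark: atom bookkeeping for the key step: the silyl-bearing carbon of 7 becomes C4a, the triflate-bearing carbon becomes C8a, chlorine ends at C5 and the acetal oxygen at C7.

Step 1
Reactants: 1 5-chlorobenzene-1,3-diol (5-chlororesorcinol)
Product: 2 4-bromo-5-chlorobenzene-1,3-diol
Conditions: NBS (1.0 equiv), THF, −78 → 0 °C
Reagents that add atoms: N-bromosuccinimide O=C1CCC(=O)N1Br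
Why: Electrophilic aromatic bromination; C4 is para to one hydroxyl and ortho to the other, the kinetically preferred site of a resorcinol, and one equivalent in the cold should stop at the monobromide.

Step 2
Reactants: 2 4-bromo-5-chlorobenzene-1,3-diol
Product: 6 3-chloro-5-hydroxy-2-(trimethylsilyl)phenyl trifluoromethanesulfonate, via bis(trimethylsilyl) ether 3 (not isolated), via C-silylated lithium phenolate 4 (not isolated), via O-silylated aryl triflate 5 (not isolated)
Conditions: HMDS, THF, 70 °C, then evaporate; n-BuLi, THF, −100 → −78 °C; Tf2O, −100 °C → rt; MeOH, citric acid (cat.), 0 °C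
Reagents that add atoms: hexamethyldisilazane C[Si](C)(C)N[Si](C)(C)C; trifluoromethanesulfonic anhydride O=S(=O)(OS(=O)(=O)C(F)(F)F)C(F)(F)F
Why: Bromine–lithium exchange followed by retro-Brook 1,3-shift moves only the silyl group of the oxygen next to the lithiated carbon onto carbon, so that oxygen alone is freed as the phenolate and triflated; the remote aryl silyl ether is methanolysed on work-up. The low temperature keeps the ortho-chloro aryllithium from losing LiCl before the shift.

Step 3
Reactants: 6 3-chloro-5-hydroxy-2-(trimethylsilyl)phenyl trifluoromethanesulfonate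
Product: 7 3-chloro-5-(methoxymethoxy)-2-(trimethylsilyl)phenyl trifluoromethanesulfonate
Conditions: MOMCl, i-Pr2NEt, CH2Cl2, 0 °C → rt
Reagents that add atoms: chloromethyl methyl ether COCCl
Why: O-alkylation of an acidic phenol with an alpha-chloro ether; no fluoride or hard nucleophile is present, so the silyl triflate unit is untouched, and the acetal is inert to fluoride later.

Step 4
Reactants: 8 2-methoxybenzene-1,3-diol (2-methoxyresorcinol)
Product: 10 2,4-dihydroxy-3-methoxybenzaldehyde, via aryl iminium chloride 9 (not isolated)
Conditions: POCl3, DMF, MeCN, −15 → 25 °C; then H2O, 50 °C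
Reagents that add atoms: N,N-dimethylformamide CN(C)C=O; water O
Why: Vilsmeier–Haack formylation at the only type of activated carbon (ortho to one hydroxyl, para to the other); the iminium group of 9 deactivates the ring against a second formylation and is hydrolysed on work-up.

Step 5
Reactants: 10 2,4-dihydroxy-3-methoxybenzaldehyde; 11 1-bromo-3-methylbut-2-ene (prenyl bromide)
Product: 12 2-hydroxy-3-methoxy-4-[(3-methylbut-2-en-1-yl)oxy]benzaldehyde
Conditions: KHCO3, DMF, 40 °C
Reagents that add atoms: none
Why: Williamson etherification; the C4 hydroxyl is para to the formyl group and the more acidic, while the C2 hydroxyl is held in a hydrogen bond to the carbonyl, so a weak base should alkylate O4 only.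

Step 6
Reactants: 12 2-hydroxy-3-methoxy-4-[(3-methylbut-2-en-1-yl)oxy]benzaldehyde
Product: 13 3-methoxy-2-(methoxymethoxy)-4-[(3-methylbut-2-en-1-yl)oxy]benzaldehyde
Conditions: MOMCl, i-Pr2NEt, CH2Cl2, 0 → 40 °C
Reagents that add atoms: chloromethyl methyl ether COCCl
Why: Acetal protection of the chelated phenol; the group withstands the heat of step 7, base, fluoride and hydride transfer, and leaves a single free phenol after the rearrangement.

Step 7
Reactants: 13 3-methoxy-2-(methoxymethoxy)-4-[(3-methylbut-2-en-1-yl)oxy]benzaldehyde
Product: 15 4-hydroxy-3-methoxy-2-(methoxymethoxy)-5-(2-methylbut-3-en-2-yl)benzaldehyde, via ortho-dienone 14 (not isolated)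
Conditions: N,N-diethylaniline, 190 °C, sealed tube, argon
Reagents that add atoms: none
Why: Aromatic Claisen rearrangement: the [3,3] shift to the only free ortho carbon inverts the allyl unit and gives the 1,1-dimethylallyl dienone 14, which enolises to the phenol. The para carbon is blocked by the formyl group, so the Cope route to a para prenyl phenol is closed, and the amine solvent speeds tautomerisation and suppresses acid-catalysed follow-up reactions.

Step 8
Reactants: 15 4-hydroxy-3-methoxy-2-(methoxymethoxy)-5-(2-methylbut-3-en-2-yl)benzaldehyde
Product: 16 3,4-dimethoxy-2-(methoxymethoxy)-5-(2-methylbut-3-en-2-yl)benzaldehyde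
Conditions: MeI, K2CO3, DMF, rt
Reagents that add atoms: iodomethane CI
Why: Williamson methylation of the single free phenol; the small electrophile tolerates the two ortho substituents.

Step 9
Reactants: 16 3,4-dimethoxy-2-(methoxymethoxy)-5-(2-methylbut-3-en-2-yl)benzaldehyde; 17 ethyl diazoacetate
Product: 19 ethyl (Z)-2-[3,4-dimethoxy-2-(methoxymethoxy)-5-(2-methylbut-3-en-2-yl)phenyl]-3-hydroxyacrylate (enol of the alpha-formyl ester), via diazonium alkoxide adduct 18 (not isolated)
Conditions: [(η5-C5H5)Fe(CO)2(THF)]BF4 (10 mol %), CH2Cl2, 0 °C, slow addition of 17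
Reagents that add atoms: none
Why: Roskamp-type homologation with 1,2-aryl shift: the diazo carbon adds to the Lewis acid-activated aldehyde, and in 18 the electron-rich aryl group migrates to the diazonium carbon as N2 leaves, giving the alpha-formyl arylacetate, which rests as its hydrogen-bonded enol. Electron-rich aryl groups favour aryl over hydride migration, and the mild cationic iron Lewis acid should leave the acetal intact.

Step 10
Reactants: 19 ethyl (Z)-2-[3,4-dimethoxy-2-(methoxymethoxy)-5-(2-methylbut-3-en-2-yl)phenyl]-3-hydroxyacrylate
Product: 20 ethyl (E)-2-[3,4-dimethoxy-2-(methoxymethoxy)-5-(2-methylbut-3-en-2-yl)phenyl]-3-methoxyacrylate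
Conditions: Me2SO4, K2CO3, acetone, rt
Reagents that add atoms: dimethyl sulfate COS(=O)(=O)OC
Why: O-alkylation of the enolate of a beta-formyl ester with a hard electrophile gives the beta-methoxyacrylate, expected mainly as the E isomer.

Step 11
Reactants: 20 ethyl (E)-2-[3,4-dimethoxy-2-(methoxymethoxy)-5-(2-methylbut-3-en-2-yl)phenyl]-3-methoxyacrylate
Product: 21 (E)-2-[3,4-dimethoxy-2-(methoxymethoxy)-5-(2-methylbut-3-en-2-yl)phenyl]-3-methoxyacrylic acid
Conditions: LiOH·H2O, THF/MeOH/H2O, 40 °C; then 1 M HCl to pH 4, 0 °C
Reagents that add atoms: lithium hydroxide [Li+].[OH-]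
Why: Saponification; the vinylogous carbonate is a poor Michael acceptor and the acetal is base-stable, and the cold, brief acidification to pH 4 spares acetal and enol ether.

Step 12
Reactants: 21 (E)-2-[3,4-dimethoxy-2-(methoxymethoxy)-5-(2-methylbut-3-en-2-yl)phenyl]-3-methoxyacrylic acid; 7 3-chloro-5-(methoxymethoxy)-2-(trimethylsilyl)phenyl trifluoromethanesulfonate
Product: 25 5-chloro-7,2'-bis(methoxymethoxy)-3',4'-dimethoxy-5'-(2-methylbut-3-en-2-yl)isoflavone, via cesium carboxylate 22 (not isolated), via aryne 23 (not isolated), via ortho-acyl cesium phenolate 24 (not isolated)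
Conditions: Cs2CO3 (0.5 equiv), MeOH, then evaporate and dry; 7 (1.5 equiv), CsF (4 equiv), THF, 125 °C, sealed tube
Reagents that add atoms: none
Why: Fluoride removes the silyl group of 7 and triflate leaves, giving aryne 23, whose triple bond is polarised by the adjacent C5 chlorine so that the carboxylate oxygen of 22 attacks C8a and the aryl anion develops at C4a beside chlorine. That anion adds to the ester carbonyl (4-exo-trig) and the strained benzoxetene alkoxide opens to the ortho-acyl phenolate 24, a net insertion into the acyl C–O bond; the closest known reaction type is the fluoride-induced insertion of arynes into carboxylic acids followed by conjugate ring closure to chromanones and chromones. The phenolate then adds to C2 of the beta-methoxy enone (6-endo-trig) and methoxide is expelled, which closes ring C at the chromone level and makes the closure irreversible. No stereocentre is formed, and the enol ether geometry is lost in the enolate. The site of the first attack is secured by the inductive effect of chlorine, which outweighs the weak and opposite influence of the remote C7 oxygen. Acyl transfer must outrun protonation of the aryl anion, which is why the acid is used as its dried cesium salt so that no acidic proton is present, and the high temperature serves the four-membered transition state. Acyl transfer must also outrun conjugate addition of the aryl anion to C2 (which would lead to a 3-arylcoumarin); the in-plane sp2 anion reaches the carbonyl carbon but is poorly aligned with the pi system at C2. The reverse prenyl group has no allylic hydrogen, so an aryne ene reaction is excluded, and the acetals are inert to fluoride.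

Step 13
Reactants: 25 5-chloro-7,2'-bis(methoxymethoxy)-3',4'-dimethoxy-5'-(2-methylbut-3-en-2-yl)isoflavone
Product: 26 7,2'-bis(methoxymethoxy)-3',4'-dimethoxy-5'-(2-methylbut-3-en-2-yl)isoflavone
Conditions: Pd(OAc)2 (5 mol %), XPhos (10 mol %), HCO2Na, DMF, 80 °C
Reagents that add atoms: none
Why: Palladium-catalysed hydrodehalogenation: zerovalent palladium inserts into the C5–Cl bond, which is activated by the peri carbonyl, formate exchanges for chloride and decarboxylates to the aryl palladium hydride, and reductive elimination gives C5–H. The ligated hydride should be consumed by this elimination faster than it can add to the hindered vinyl group or the trisubstituted chromone alkene.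

Step 14
Reactants: 26 7,2'-bis(methoxymethoxy)-3',4'-dimethoxy-5'-(2-methylbut-3-en-2-yl)isoflavone
Product: 28 (3R,4R)-7,2'-bis(methoxymethoxy)-3',4'-dimethoxy-5'-(2-methylbut-3-en-2-yl)isoflavan-4-ol (3-aryl cis to 4-hydroxyl), via racemic isoflavanone 27 (not isolated)
Conditions: RuCl[(R,R)-TsDPEN](p-cymene) (3 mol %), HCO2H/Et3N (5:2), EtOAc, 40 °C
Reagents that add atoms: none
Why: Noyori-type asymmetric transfer hydrogenation with dynamic kinetic resolution: the ruthenium hydride first reduces C2=C3 to 27, which racemises through its enol in the amine–formic acid medium while the catalyst reduces the ketone of one enantiomer faster. The (R,R) ligand sets C4 as R, as for aryl ketones in general, and hydride delivery anti to the 3-aryl group makes the alcohol cis, which fixes C3 as R; the isolated alkene and the acetals are inert.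

Step 15
Reactants: 28 (3R,4R)-7,2'-bis(methoxymethoxy)-3',4'-dimethoxy-5'-(2-methylbut-3-en-2-yl)isoflavan-4-ol
Product: 29 (3R)-7,2'-bis(methoxymethoxy)-3',4'-dimethoxy-5'-(2-methylbut-3-en-2-yl)isoflavanone
Conditions: Dess–Martin periodinane, NaHCO3, CH2Cl2, 0 °C
Reagents that add atoms: none
Why: Dess–Martin oxidation of the benzylic alcohol under buffered, non-basic conditions removes the C4 stereocentre and should leave the C3–H, now alpha to the ketone, untouched; both phenols are masked, so the oxidant has no other target.

Step 16
Reactants: 29 (3R)-7,2'-bis(methoxymethoxy)-3',4'-dimethoxy-5'-(2-methylbut-3-en-2-yl)isoflavanone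
Product: 30 pervilleanone [(3R)-7,2'-dihydroxy-3',4'-dimethoxy-5'-(2-methylbut-3-en-2-yl)isoflavanone]
Conditions: ZnBr2, n-PrSH, CH2Cl2, 0 °C, 10 min
Reagents that add atoms: none
Why: Lewis acid-assisted acetal exchange: ZnBr2 activates each methoxymethyl ether and the thiol captures the methoxymethyl cation as an O,S-acetal, freeing the phenols within minutes. No base is present and the contact time is short, so enolisation at C3 and dehydration of the 2'-hydroxy ketone should not compete.

## Compound list

1 | 5-chlorobenzene-1,3-diol (5-chlororesorcinol) | Oc1cc(O)cc(Cl)c1 | starting material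
2 | 4-bromo-5-chlorobenzene-1,3-diol | Oc1cc(O)c(Br)c(Cl)c1 | intermediate
3 | 4-bromo-5-chloro-1,3-bis(trimethylsilyloxy)benzene | C[Si](C)(C)Oc1cc(O[Si](C)(C)C)c(Br)c(Cl)c1 | intermediate
4 | lithium 3-chloro-2-(trimethylsilyl)-5-(trimethylsilyloxy)phenolate | [Li+].[O-]c1cc(O[Si](C)(C)C)cc(Cl)c1[Si](C)(C)C | intermediate
5 | 3-chloro-2-(trimethylsilyl)-5-(trimethylsilyloxy)phenyl trifluoromethanesulfonate | C[Si](C)(C)Oc1cc(Cl)c([Si](C)(C)C)c(OS(=O)(=O)C(F)(F)F)c1 | intermediate
6 | 3-chloro-5-hydroxy-2-(trimethylsilyl)phenyl trifluoromethanesulfonate | Oc1cc(Cl)c([Si](C)(C)C)c(OS(=O)(=O)C(F)(F)F)c1 | intermediate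
7 | 3-chloro-5-(methoxymethoxy)-2-(trimethylsilyl)phenyl trifluoromethanesulfonate | COCOc1cc(Cl)c([Si](C)(C)C)c(OS(=O)(=O)C(F)(F)F)c1 | intermediate
8 | 2-methoxybenzene-1,3-diol (2-methoxyresorcinol) | COc1c(O)cccc1O | starting material
9 | N-[(2,4-dihydroxy-3-methoxyphenyl)methylidene]-N-methylmethanaminium chloride | C[N+](C)=Cc1ccc(O)c(OC)c1O.[Cl-] | intermediate
10 | 2,4-dihydroxy-3-methoxybenzaldehyde | O=Cc1ccc(O)c(OC)c1O | intermediate
11 | 1-bromo-3-methylbut-2-ene (prenyl bromide) | CC(C)=CCBr | starting material
12 | 2-hydroxy-3-methoxy-4-[(3-methylbut-2-en-1-yl)oxy]benzaldehyde | O=Cc1ccc(OCC=C(C)C)c(OC)c1O | intermediate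
13 | 3-methoxy-2-(methoxymethoxy)-4-[(3-methylbut-2-en-1-yl)oxy]benzaldehyde | O=Cc1ccc(OCC=C(C)C)c(OC)c1OCOC | intermediate
14 | 5-methoxy-6-(methoxymethoxy)-3-(2-methylbut-3-en-2-yl)-4-oxocyclohexa-1,5-diene-1-carbaldehyde (racemic) | O=CC1=CC(C(C)(C)C=C)C(=O)C(OC)=C1OCOC | intermediate
15 | 4-hydroxy-3-methoxy-2-(methoxymethoxy)-5-(2-methylbut-3-en-2-yl)benzaldehyde | O=Cc1cc(C(C)(C)C=C)c(O)c(OC)c1OCOC | intermediate
16 | 3,4-dimethoxy-2-(methoxymethoxy)-5-(2-methylbut-3-en-2-yl)benzaldehyde | O=Cc1cc(C(C)(C)C=C)c(OC)c(OC)c1OCOC | intermediate
17 | ethyl diazoacetate | CCOC(=O)C=[N+]=[N-] | starting material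
18 | ethyl 2-diazonio-3-[3,4-dimethoxy-2-(methoxymethoxy)-5-(2-methylbut-3-en-2-yl)phenyl]-3-oxidopropanoate (Lewis acid-bound) | CCOC(=O)C([N+]#N)C([O-])c1cc(C(C)(C)C=C)c(OC)c(OC)c1OCOC | intermediate
19 | ethyl (Z)-2-[3,4-dimethoxy-2-(methoxymethoxy)-5-(2-methylbut-3-en-2-yl)phenyl]-3-hydroxyacrylate | O/C=C(\C(=O)OCC)c1cc(C(C)(C)C=C)c(OC)c(OC)c1OCOC | intermediate
20 | ethyl (E)-2-[3,4-dimethoxy-2-(methoxymethoxy)-5-(2-methylbut-3-en-2-yl)phenyl]-3-methoxyacrylate | CO/C=C(/C(=O)OCC)c1cc(C(C)(C)C=C)c(OC)c(OC)c1OCOC | intermediate
21 | (E)-2-[3,4-dimethoxy-2-(methoxymethoxy)-5-(2-methylbut-3-en-2-yl)phenyl]-3-methoxyacrylic acid | CO/C=C(/C(=O)O)c1cc(C(C)(C)C=C)c(OC)c(OC)c1OCOC | intermediate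
22 | cesium (E)-2-[3,4-dimethoxy-2-(methoxymethoxy)-5-(2-methylbut-3-en-2-yl)phenyl]-3-methoxyacrylate | [Cs+].CO/C=C(/C(=O)[O-])c1cc(C(C)(C)C=C)c(OC)c(OC)c1OCOC | intermediate
23 | 3-chloro-5-(methoxymethoxy)benzyne (1,2-didehydrobenzene) | COCOC1=CC#CC(Cl)=C1 | intermediate
24 | cesium 3-chloro-2-{(E)-2-[3,4-dimethoxy-2-(methoxymethoxy)-5-(2-methylbut-3-en-2-yl)phenyl]-3-methoxyacryloyl}-5-(methoxymethoxy)phenolate | [Cs+].CO/C=C(/C(=O)c1c([O-])cc(OCOC)cc1Cl)c1cc(C(C)(C)C=C)c(OC)c(OC)c1OCOC | intermediate
25 | 5-chloro-7,2'-bis(methoxymethoxy)-3',4'-dimethoxy-5'-(2-methylbut-3-en-2-yl)isoflavone | C=CC(C)(C)c1cc(-c2coc3cc(OCOC)cc(Cl)c3c2=O)c(OCOC)c(OC)c1OC | intermediate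
26 | 7,2'-bis(methoxymethoxy)-3',4'-dimethoxy-5'-(2-methylbut-3-en-2-yl)isoflavone | C=CC(C)(C)c1cc(-c2coc3cc(OCOC)ccc3c2=O)c(OCOC)c(OC)c1OC | intermediate
27 | racemic 7,2'-bis(methoxymethoxy)-3',4'-dimethoxy-5'-(2-methylbut-3-en-2-yl)isoflavanone | C=CC(C)(C)c1cc(C2COc3cc(OCOC)ccc3C2=O)c(OCOC)c(OC)c1OC | intermediate
28 | (3R,4R)-7,2'-bis(methoxymethoxy)-3',4'-dimethoxy-5'-(2-methylbut-3-en-2-yl)isoflavan-4-ol | C=CC(C)(C)c1cc([C@@H]2COc3cc(OCOC)ccc3[C@@H]2O)c(OCOC)c(OC)c1OC | intermediate
29 | (3R)-7,2'-bis(methoxymethoxy)-3',4'-dimethoxy-5'-(2-methylbut-3-en-2-yl)isoflavanone | C=CC(C)(C)c1cc([C@@H]2COc3cc(OCOC)ccc3C2=O)c(OCOC)c(OC)c1OC | intermediate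
30 | pervilleanone, (3R)-7,2'-dihydroxy-3',4'-dimethoxy-5'-(2-methylbut-3-en-2-yl)isoflavanone | C=CC(C)(C)c1cc([C@@H]2COc3cc(O)ccc3C2=O)c(O)c(OC)c1OC | target

## Step count and least certain steps

Total: 16 steps. Longest linear sequence: 13 steps (steps 4 to 16, from 8); the ring A branch (steps 1 to 3) joins at step 12.

Step 12 (key step). What may go wrong: protonation of the aryl anion by adventitious water before acyl transfer, loss of chloride from the aryl anion to give a second aryne, conjugate addition of the aryl anion to C2, or consumption of the aryne by the methoxide that the ring closure releases. Fallback: from 21, esterification (DCC, DMAP) with 2-bromo-5-(methoxymethoxy)phenol F1, itself available from commercial 4-bromoresorcinol by methoxymethylation of the hydroxyl remote from bromine, would give 2-bromo-5-(methoxymethoxy)phenyl (E)-2-[3,4-dimethoxy-2-(methoxymethoxy)-5-(2-methylbut-3-en-2-yl)phenyl]-3-methoxyacrylate F2. Bromine–lithium exchange (t-BuLi, THF, −100 °C) would generate the same kind of aryl anion without an aryne; the anionic Fries-type O to C acyl shift and, on warming, the phenolate ring closure would lead to 26. The route is rejoined at 26, and step 13 is no longer needed.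

Step 9. What may go wrong: hydride instead of aryl migration in 18, loss of the acetal under the Lewis acid followed by cyclisation onto the enol, or cyclopropanation of the vinyl group by an iron carbene. Fallback: from 16, addition of trichloromethanide (sodium trichloroacetate, trichloroacetic acid, DMF) would give 2,2,2-trichloro-1-[3,4-dimethoxy-2-(methoxymethoxy)-5-(2-methylbut-3-en-2-yl)phenyl]ethanol F3. Jocic-type reductive homologation (NaBH4, NaOH, t-BuOH, 55 °C) would give [3,4-dimethoxy-2-(methoxymethoxy)-5-(2-methylbut-3-en-2-yl)phenyl]acetic acid F4, and esterification (EtI, K2CO3, DMF) its ethyl ester F5. Crossed Claisen formylation (NaH, ethyl formate) returns to the route at 19.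

Step 13. What may go wrong: competing conjugate reduction of the chromone or hydrogenation of the vinyl group by palladium hydride, or slow oxidative addition. Fallback: from 25, Miyaura borylation (Pd2(dba)3, XPhos, B2pin2, KOAc, dioxane, 100 °C) would give 7,2'-bis(methoxymethoxy)-3',4'-dimethoxy-5'-(2-methylbut-3-en-2-yl)-5-(4,4,5,5-tetramethyl-1,3,2-dioxaborolan-2-yl)isoflavone F6. Fluoride-assisted protodeboronation (CsF, H2O, dioxane, 80 °C) would then give 26 with no hydride source in either step.

Step 14. What may go wrong: incomplete conjugate reduction, or racemisation of 27 that is too slow relative to ketone reduction with this crowded 2'-substituted aryl group, which would lower enantiomeric and diastereomeric purity. Fallback: from 26, acid methanolysis of both acetals (2 M HCl, MeOH/THF, 50 °C; safe here because no stereocentre exists yet) would give 7,2'-dihydroxy-3',4'-dimethoxy-5'-(2-methylbut-3-en-2-yl)isoflavone F7. Enzymatic reduction of C2=C3 with recombinant isoflavone reductase (NADPH regenerated with glucose 6-phosphate and its dehydrogenase, phosphate buffer pH 7, 30 °C), the enzyme class that converts 2'-hydroxyisoflavones into (3R)-isoflavanones, would give 30 directly; steps 15 and 16 then fall away. The open point of this fallback is whether the enzyme accepts the extra C3' methoxy and C5' alkyl groups.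

Step 16. What may go wrong: erosion of the C3 configuration by Lewis acid-promoted enolisation, cyclodehydration of the freed 2'-hydroxy ketone, or slow cleavage of the hindered C2' acetal. Fallback: from 26, the free isoflavone F7 (prepared as in the fallback for step 14) would be silylated (TBSCl, imidazole, DMF) to 7,2'-bis(tert-butyldimethylsilyloxy)-3',4'-dimethoxy-5'-(2-methylbut-3-en-2-yl)isoflavone F8. The conditions of step 14 would give the (3R,4R)-isoflavan-4-ol F9 and those of step 15 the (3R)-isoflavanone F10. Acetic acid-buffered TBAF (THF, 0 °C) would then give 30 under nearly neutral conditions.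

## Further compounds

F1 | step 12 | 2-bromo-5-(methoxymethoxy)phenol | Oc1cc(OCOC)ccc1Br
F2 | step 12 | 2-bromo-5-(methoxymethoxy)phenyl (E)-2-[3,4-dimethoxy-2-(methoxymethoxy)-5-(2-methylbut-3-en-2-yl)phenyl]-3-methoxyacrylate | CO/C=C(/C(=O)Oc1cc(OCOC)ccc1Br)c1cc(C(C)(C)C=C)c(OC)c(OC)c1OCOC
F3 | step 9 | 2,2,2-trichloro-1-[3,4-dimethoxy-2-(methoxymethoxy)-5-(2-methylbut-3-en-2-yl)phenyl]ethanol (racemic) | OC(c1cc(C(C)(C)C=C)c(OC)c(OC)c1OCOC)C(Cl)(Cl)Cl
F4 | step 9 | [3,4-dimethoxy-2-(methoxymethoxy)-5-(2-methylbut-3-en-2-yl)phenyl]acetic acid | OC(=O)Cc1cc(C(C)(C)C=C)c(OC)c(OC)c1OCOC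
F5 | step 9 | ethyl [3,4-dimethoxy-2-(methoxymethoxy)-5-(2-methylbut-3-en-2-yl)phenyl]acetate | CCOC(=O)Cc1cc(C(C)(C)C=C)c(OC)c(OC)c1OCOC
F6 | step 13 | 7,2'-bis(methoxymethoxy)-3',4'-dimethoxy-5'-(2-methylbut-3-en-2-yl)-5-(4,4,5,5-tetramethyl-1,3,2-dioxaborolan-2-yl)isoflavone | C=CC(C)(C)c1cc(-c2coc3cc(OCOC)cc(B4OC(C)(C)C(C)(C)O4)c3c2=O)c(OCOC)c(OC)c1OC
F7 | step 14 | 7,2'-dihydroxy-3',4'-dimethoxy-5'-(2-methylbut-3-en-2-yl)isoflavone | C=CC(C)(C)c1cc(-c2coc3cc(O)ccc3c2=O)c(O)c(OC)c1OC
F8 | step 16 | 7,2'-bis(tert-butyldimethylsilyloxy)-3',4'-dimethoxy-5'-(2-methylbut-3-en-2-yl)isoflavone | C=CC(C)(C)c1cc(-c2coc3cc(O[Si](C)(C)C(C)(C)C)ccc3c2=O)c(O[Si](C)(C)C(C)(C)C)c(OC)c1OC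
F9 | step 16 | (3R,4R)-7,2'-bis(tert-butyldimethylsilyloxy)-3',4'-dimethoxy-5'-(2-methylbut-3-en-2-yl)isoflavan-4-ol | C=CC(C)(C)c1cc([C@@H]2COc3cc(O[Si](C)(C)C(C)(C)C)ccc3[C@@H]2O)c(O[Si](C)(C)C(C)(C)C)c(OC)c1OC
F10 | step 16 | (3R)-7,2'-bis(tert-butyldimethylsilyloxy)-3',4'-dimethoxy-5'-(2-methylbut-3-en-2-yl)isoflavanone | C=CC(C)(C)c1cc([C@@H]2COc3cc(O[Si](C)(C)C(C)(C)C)ccc3C2=O)c(O[Si](C)(C)C(C)(C)C)c(OC)c1OC
A1 | alternative 1 | 2-methoxy-6-(2-methylbut-3-en-2-yl)-3-(triisopropylsilyloxy)phenol | C=CC(C)(C)c1ccc(O[Si](C(C)C)(C(C)C)C(C)C)c(OC)c1O
A2 | alternative 1 | (4-bromo-2-methoxyphenoxy)triisopropylsilane | COc1cc(Br)ccc1O[Si](C(C)C)(C(C)C)C(C)C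
A3 | alternative 2 | (R)-7-O-(tert-butyldimethylsilyl)pervilleanone | C=CC(C)(C)c1cc([C@@H]2COc3cc(O[Si](C)(C)C(C)(C)C)ccc3C2=O)c(O)c(OC)c1OC
A4 | alternative 2 | 4-(tert-butyldimethylsilyloxy)-2-{2-[2-hydroxy-3,4-dimethoxy-5-(2-methylbut-3-en-2-yl)phenyl]-2-(4-methylphenylsulfonyl)ethoxy}benzaldehyde (racemic) | O=Cc1ccc(O[Si](C)(C)C(C)(C)C)cc1OCC(c1cc(C(C)(C)C=C)c(OC)c(OC)c1O)S(=O)(=O)c1ccc(C)cc1
A5 | alternative 3 | (R)-7,2'-bis-O-(triisopropylsilyl)pervilleanone | C=CC(C)(C)c1cc([C@@H]2COc3cc(O[Si](C(C)C)(C(C)C)C(C)C)ccc3C2=O)c(O[Si](C(C)C)(C(C)C)C(C)C)c(OC)c1OC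
A6 | alternative 3 | 2-diazo-2-[3,4-dimethoxy-5-(2-methylbut-3-en-2-yl)-2-(triisopropylsilyloxy)phenyl]-1-[2-methoxy-4-(triisopropylsilyloxy)phenyl]ethanone | COc1cc(O[Si](C(C)C)(C(C)C)C(C)C)ccc1C(=O)C(=[N+]=[N-])c1cc(C(C)(C)C=C)c(OC)c(OC)c1O[Si](C(C)C)(C(C)C)C(C)C
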